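The route rests on cutting the (E)-allylic aryl ether O7–C1'H2–C2'H=C3'(CH3) that hangs from the benzo ring (ring A) of the coumarin (side chain numbered C1' at OCH2 to C11' at the tertiary carbinol). One flask joins three pieces: zirconium-catalysed syn methylalumination of a terminal C2'≡C3' alkyne makes the C3'–CH3 bond, and the C2'-alkenylalane is then alkylated by a ring A aryloxymethyl chloride, making C1'–C2' and fixing the E geometry. The alkyne is the C2'–C11' enyne that already holds the (E)-C6'=C7' alkene, the tartrate-derived C9'/C10' diol as acetonide and the C11' carbinol as triethylsilyl ether.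

Key step: step 11

Remark: the alkenylaluminium intermediate 19 is aggregated in solution and is drawn as the monomeric dimethylalane.

Step 1
Reactants: 1 dimethyl (4S,5S)-2,2-dimethyl-1,3-dioxolane-4,5-dicarboxylate (the acetonide of dimethyl D-tartrate)
Product: 3 methyl (4S,5R)-5-(hydroxymethyl)-2,2-dimethyl-1,3-dioxolane-4-carboxylate, via formyl ester 2 (not isolated)
Conditions: NaBH4 (0.6 equiv), MeOH, 0 °C; stopped at partial conversion, recovered 1 recycled
Reagents that add atoms: none
Why: Borohydride reduction of an α-alkoxy ester, run with a deficit of hydride so that the C2-symmetric diester should be reduced mainly on one side; neither stereocentre is touched.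

Step 2
Reactants: 3 methyl (4S,5R)-5-(hydroxymethyl)-2,2-dimethyl-1,3-dioxolane-4-carboxylate
Product: 5 2-[(4S,5R)-5-(hydroxymethyl)-2,2-dimethyl-1,3-dioxolan-4-yl]propan-2-ol, via methyl ketone 4 (not isolated)
Conditions: MeMgBr (4 equiv), THF, 0 °C → rt; aq. NH4Cl
Reagents that add atoms: methylmagnesium bromide, C[Mg]Br
Why: Double Grignard addition to an ester installs the C11' gem-dimethyl carbinol; addition to the transient α-alkoxy ketone should outrun enolisation, so C10' keeps its configuration.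

Step 3
Reactants: 5 2-[(4S,5R)-5-(hydroxymethyl)-2,2-dimethyl-1,3-dioxolan-4-yl]propan-2-ol
Product: 7 {(4R,5S)-2,2-dimethyl-5-[2-(triethylsilyloxy)propan-2-yl]-1,3-dioxolan-4-yl}methyl trifluoromethanesulfonate, via hydroxy triflate 6 (not isolated)
Conditions: Tf2O (1.05 equiv), 2,6-lutidine (3 equiv), CH2Cl2, −78 °C; then TESOTf (1.3 equiv), −78 → 0 °C; rapid filtration through cold silica, used at once
Reagents that add atoms: trifluoromethanesulfonic anhydride, O=S(=O)(OS(=O)(=O)C(F)(F)F)C(F)(F)F; triethylsilyl trifluoromethanesulfonate, CC[Si](CC)(CC)OS(=O)(=O)C(F)(F)F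
Why: One-pot selective sulfonylation then silylation: the primary hydroxyl should be triflated far faster than the tertiary one at −78 °C, the tertiary hydroxyl is then capped by the silyl triflate, and cyclisation onto the triflate is disfavoured because it would give a trans-fused bicycle on the trans-dioxolane.

Step 4
Reactants: 8 2,3-dihydrofuran; 7 {(4R,5S)-2,2-dimethyl-5-[2-(triethylsilyloxy)propan-2-yl]-1,3-dioxolan-4-yl}methyl trifluoromethanesulfonate
Product: 10 5-({(4R,5S)-2,2-dimethyl-5-[2-(triethylsilyloxy)propan-2-yl]-1,3-dioxolan-4-yl}methyl)-2,3-dihydrofuran, via 5-lithio-2,3-dihydrofuran 9 (not isolated)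
Conditions: 8 (2.0 equiv), t-BuLi (1.8 equiv), THF, −78 → 0 °C; then 7, THF, −78 → −20 °C; Et3N-deactivated silica
Reagents that add atoms: none
Why: α-Lithiation of the cyclic enol ether followed by SN2 alkylation forms the C7'–C8' bond; a triflate is chosen because a β-oxygenated primary carbon is too sluggish as an iodide, and no stereocentre takes part.

Step 5
Reactants: 10 5-({(4R,5S)-2,2-dimethyl-5-[2-(triethylsilyloxy)propan-2-yl]-1,3-dioxolan-4-yl}methyl)-2,3-dihydrofuran
Product: 11 (3E)-5-{(4R,5S)-2,2-dimethyl-5-[2-(triethylsilyloxy)propan-2-yl]-1,3-dioxolan-4-yl}-4-methylpent-3-en-1-ol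
Conditions: MeMgBr (3 equiv), NiCl2(PPh3)2 (5 mol %), PhMe, 60 °C; aq. NH4Cl
Reagents that add atoms: methylmagnesium bromide, C[Mg]Br
Why: Nickel-catalysed Grignard coupling of a cyclic enol ether (Wenkert-type ring opening of a 5-alkyl-2,3-dihydrofuran): zerovalent nickel inserts into the alkenyl C–O bond and methyl replaces oxygen with retention, so the ring geometry should become the (E)-C6'=C7' alkene.

Step 6
Reactants: 11 (3E)-5-{(4R,5S)-2,2-dimethyl-5-[2-(triethylsilyloxy)propan-2-yl]-1,3-dioxolan-4-yl}-4-methylpent-3-en-1-ol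
Product: 12 (4R,5S)-4-[(2E)-5-iodo-2-methylpent-2-en-1-yl]-2,2-dimethyl-5-[2-(triethylsilyloxy)propan-2-yl]-1,3-dioxolane
Conditions: I2, PPh3, imidazole, CH2Cl2, 0 °C → rt
Reagents that add atoms: iodine, II
Why: Appel-type iodination of a primary alcohol through its alkoxyphosphonium salt; the imidazole buffer should keep the acetonide and the silyl ether intact.

Step 7
Reactants: 12 (4R,5S)-4-[(2E)-5-iodo-2-methylpent-2-en-1-yl]-2,2-dimethyl-5-[2-(triethylsilyloxy)propan-2-yl]-1,3-dioxolane
Product: 13 (4R,5S)-2,2-dimethyl-4-[(2E)-2-methylhept-2-en-6-yn-1-yl]-5-[2-(triethylsilyloxy)propan-2-yl]-1,3-dioxolane (the C2'–C11' enyne)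
Conditions: LiC≡CH·H2NCH2CH2NH2 (3 equiv), DMSO, 10 °C → rt
Reagents that add atoms: lithium acetylide–ethylenediamine complex, [Li]C#C.NCCN
Why: SN2 alkylation of an acetylide by a primary homoallylic iodide in DMSO, where substitution should outrun E2 elimination; it forms the C3'–C4' bond.

Step 8
Reactants: 14 5,7-dihydroxycoumarin (5,7-dihydroxy-2H-chromen-2-one)
Product: 15 5-hydroxy-7-[(methylsulfanyl)methoxy]-2H-chromen-2-one
Conditions: NaH (1.0 equiv), DMF, 0 °C; then ClCH2SMe (1.0 equiv), 0 °C → rt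
Reagents that add atoms: chloromethyl methyl sulfide, CSCCl
Why: Williamson etherification of the monophenoxide; O7 should react preferentially because its oxide is conjugated para through C4a to the lactone carbonyl and is unhindered, whereas O5 is flanked by the peri C4–H.

Step 9
Reactants: 15 5-hydroxy-7-[(methylsulfanyl)methoxy]-2H-chromen-2-one
Product: 16 5-[(tert-butyldimethylsilyl)oxy]-7-[(methylsulfanyl)methoxy]-2H-chromen-2-one
Conditions: TBSCl, imidazole, DMF, rt
Reagents that add atoms: tert-butyldimethylsilyl chloride, CC(C)(C)[Si](C)(C)Cl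
Why: Standard imidazole-mediated silylation of the remaining phenol, which must be masked before any organoaluminium reagent is present.

Step 10
Reactants: 16 5-[(tert-butyldimethylsilyl)oxy]-7-[(methylsulfanyl)methoxy]-2H-chromen-2-one
Product: 17 5-[(tert-butyldimethylsilyl)oxy]-7-(chloromethoxy)-2H-chromen-2-one
Conditions: SO2Cl2 (1.0 equiv), CH2Cl2, −78 → 0 °C; volatiles removed in vacuo, crude 17 used at once
Reagents that add atoms: sulfuryl chloride, O=S(=O)(Cl)Cl
Why: Chlorinolysis of an O,S-acetal (S-chlorination, then loss of MeSCl) is the established way from aryl methylthiomethyl ethers to aryl chloromethyl ethers and, with one equivalent at low temperature, should be faster than chlorination of ring A.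

Step 11
Reactants: 13 the C2'–C11' enyne; 17 5-[(tert-butyldimethylsilyl)oxy]-7-(chloromethoxy)-2H-chromen-2-one; 18 trimethylaluminium
Product: 20 5-[(tert-butyldimethylsilyl)oxy]-7-{[(2E,6E)-8-{(4R,5S)-2,2-dimethyl-5-[2-(triethylsilyloxy)propan-2-yl]-1,3-dioxolan-4-yl}-3,7-dimethylocta-2,6-dien-1-yl]oxy}-2H-chromen-2-one, via alkenyldimethylalane 19 (not isolated)
Conditions: 18 (3 equiv), Cp2ZrCl2 (10 mol %), H2O (1.5 equiv), CH2Cl2, −20 °C; CH2Cl2 and free AlMe3 removed in vacuo at 0 °C; then 17 (1.5 equiv), CH2Cl2, −78 → −20 °C; aq. potassium sodium tartrate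
Reagents that add atoms: trimethylaluminium (18), C[Al](C)C
Why: Proposed new method: Cp2ZrCl2 and AlMe3, activated by the aluminoxane formed from water, give a methylzirconium–aluminium species that adds CH3 to C3' and metal to terminal C2' of 13 across the same face of the triple bond, and the alkenyl group ends on aluminium as 19. The aluminium centre then pulls chloride from the α-chloro ether 17 and the aryloxymethyl oxocarbenium ion is captured at C2', the carbon bearing aluminium, because attack there places the positive charge on tertiary C3' β to the C–Al bond; loss of Me2AlCl then gives the ether with retention of alkene geometry. The closest known reaction type is zirconium-catalysed methylalumination of terminal alkynes followed by capture of the alkenylalane or its lithium alanate by chloromethyl methyl ether, paraformaldehyde or chloroformates, whereas an aryloxymethyl chloride that carries a lactone has not served in this role. No ring is closed and no stereocentre is created, and C9' and C10' lie far from every reacting site. The step needs methyl delivery to C3' and E geometry, which the terminal alkyne, the syn addition and the retentive substitution at C2' should secure. It also needs chemoselectivity, which rests on the inertness of the isolated trisubstituted C6'=C7' alkene to carbometalation, on the low carbonyl reactivity of the neutral alane towards the ring B lactone once free AlMe3 has been stripped off, and on the low temperature that should spare the acetonide and both silyl ethers.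

Step 12
Reactants: 20 the fully protected ether from step 11
Product: 23 5-hydroxy-7-{[(2E,6E,9R,10S)-9,10,11-trihydroxy-3,7,11-trimethyldodeca-2,6-dien-1-yl]oxy}-2H-chromen-2-one (CNP0174708.4), via 5-hydroxycoumarin ether 21 (not isolated), via tertiary alcohol acetonide 22 (not isolated)
Conditions: TBAF (1.1 equiv), THF, 0 °C; then 1 M aq. HCl added to the same flask, rt → 40 °C; aq. NaHCO3
Reagents that add atoms: none
Why: Fluoride-induced cleavage of the aryl silyl ether, then acid-catalysed hydrolysis of the tertiary silyl ether and of the isopropylidene ketal; dilute acid should neither protonate the trisubstituted alkenes nor ionise the allylic aryl ether, and no C–O bond at C9' or C10' is broken, so both configurations are kept.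

Compound list
1 | dimethyl (4S,5S)-2,2-dimethyl-1,3-dioxolane-4,5-dicarboxylate | COC(=O)[C@H]1OC(C)(C)O[C@@H]1C(=O)OC | starting material
2 | methyl (4S,5S)-5-formyl-2,2-dimethyl-1,3-dioxolane-4-carboxylate | O=C[C@H]1OC(C)(C)O[C@@H]1C(=O)OC | intermediate
3 | methyl (4S,5R)-5-(hydroxymethyl)-2,2-dimethyl-1,3-dioxolane-4-carboxylate | OC[C@H]1OC(C)(C)O[C@@H]1C(=O)OC | intermediate
4 | 1-[(4S,5R)-5-(hydroxymethyl)-2,2-dimethyl-1,3-dioxolan-4-yl]ethan-1-one | OC[C@H]1OC(C)(C)O[C@@H]1C(C)=O | intermediate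
5 | 2-[(4S,5R)-5-(hydroxymethyl)-2,2-dimethyl-1,3-dioxolan-4-yl]propan-2-ol | OC[C@H]1OC(C)(C)O[C@@H]1C(C)(C)O | intermediate
6 | [(4R,5S)-5-(2-hydroxypropan-2-yl)-2,2-dimethyl-1,3-dioxolan-4-yl]methyl trifluoromethanesulfonate | O=S(=O)(OC[C@H]1OC(C)(C)O[C@@H]1C(C)(C)O)C(F)(F)F | intermediate
7 | {(4R,5S)-2,2-dimethyl-5-[2-(triethylsilyloxy)propan-2-yl]-1,3-dioxolan-4-yl}methyl trifluoromethanesulfonate | O=S(=O)(OC[C@H]1OC(C)(C)O[C@@H]1C(C)(C)O[Si](CC)(CC)CC)C(F)(F)F | intermediate
8 | 2,3-dihydrofuran | C1=COCC1 | starting material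
9 | 5-lithio-2,3-dihydrofuran | [Li]C1=CCCO1 | intermediate
10 | 5-({(4R,5S)-2,2-dimethyl-5-[2-(triethylsilyloxy)propan-2-yl]-1,3-dioxolan-4-yl}methyl)-2,3-dihydrofuran | C1CC=C(O1)C[C@H]2OC(C)(C)O[C@@H]2C(C)(C)O[Si](CC)(CC)CC | intermediate
11 | (3E)-5-{(4R,5S)-2,2-dimethyl-5-[2-(triethylsilyloxy)propan-2-yl]-1,3-dioxolan-4-yl}-4-methylpent-3-en-1-ol | OCC/C=C(\C)C[C@H]1OC(C)(C)O[C@@H]1C(C)(C)O[Si](CC)(CC)CC | intermediate
12 | (4R,5S)-4-[(2E)-5-iodo-2-methylpent-2-en-1-yl]-2,2-dimethyl-5-[2-(triethylsilyloxy)propan-2-yl]-1,3-dioxolane | ICC/C=C(\C)C[C@H]1OC(C)(C)O[C@@H]1C(C)(C)O[Si](CC)(CC)CC | intermediate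
13 | (4R,5S)-2,2-dimethyl-4-[(2E)-2-methylhept-2-en-6-yn-1-yl]-5-[2-(triethylsilyloxy)propan-2-yl]-1,3-dioxolane | C#CCC/C=C(\C)C[C@H]1OC(C)(C)O[C@@H]1C(C)(C)O[Si](CC)(CC)CC | intermediate
14 | 5,7-dihydroxy-2H-chromen-2-one (5,7-dihydroxycoumarin) | O=c1ccc2c(O)cc(O)cc2o1 | starting material
15 | 5-hydroxy-7-[(methylsulfanyl)methoxy]-2H-chromen-2-one | O=c1ccc2c(O)cc(OCSC)cc2o1 | intermediate
16 | 5-[(tert-butyldimethylsilyl)oxy]-7-[(methylsulfanyl)methoxy]-2H-chromen-2-one | O=c1ccc2c(O[Si](C)(C)C(C)(C)C)cc(OCSC)cc2o1 | intermediate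
17 | 5-[(tert-butyldimethylsilyl)oxy]-7-(chloromethoxy)-2H-chromen-2-one | O=c1ccc2c(O[Si](C)(C)C(C)(C)C)cc(OCCl)cc2o1 | intermediate
18 | trimethylaluminium | C[Al](C)C | starting material
19 | [(1E,5E)-7-{(4R,5S)-2,2-dimethyl-5-[2-(triethylsilyloxy)propan-2-yl]-1,3-dioxolan-4-yl}-2,6-dimethylhepta-1,5-dien-1-yl]dimethylalumane | C[Al](C)/C=C(\C)CC/C=C(\C)C[C@H]1OC(C)(C)O[C@@H]1C(C)(C)O[Si](CC)(CC)CC | intermediate
20 | 5-[(tert-butyldimethylsilyl)oxy]-7-{[(2E,6E)-8-{(4R,5S)-2,2-dimethyl-5-[2-(triethylsilyloxy)propan-2-yl]-1,3-dioxolan-4-yl}-3,7-dimethylocta-2,6-dien-1-yl]oxy}-2H-chromen-2-one | O=c1ccc2c(O[Si](C)(C)C(C)(C)C)cc(OC/C=C(\C)CC/C=C(\C)C[C@H]3OC(C)(C)O[C@@H]3C(C)(C)O[Si](CC)(CC)CC)cc2o1 | intermediate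
21 | 7-{[(2E,6E)-8-{(4R,5S)-2,2-dimethyl-5-[2-(triethylsilyloxy)propan-2-yl]-1,3-dioxolan-4-yl}-3,7-dimethylocta-2,6-dien-1-yl]oxy}-5-hydroxy-2H-chromen-2-one | O=c1ccc2c(O)cc(OC/C=C(\C)CC/C=C(\C)C[C@H]3OC(C)(C)O[C@@H]3C(C)(C)O[Si](CC)(CC)CC)cc2o1 | intermediate
22 | 5-hydroxy-7-{[(2E,6E)-8-[(4R,5S)-5-(2-hydroxypropan-2-yl)-2,2-dimethyl-1,3-dioxolan-4-yl]-3,7-dimethylocta-2,6-dien-1-yl]oxy}-2H-chromen-2-one | O=c1ccc2c(O)cc(OC/C=C(\C)CC/C=C(\C)C[C@H]3OC(C)(C)O[C@@H]3C(C)(C)O)cc2o1 | intermediate
23 | 5-hydroxy-7-{[(2E,6E,9R,10S)-9,10,11-trihydroxy-3,7,11-trimethyldodeca-2,6-dien-1-yl]oxy}-2H-chromen-2-one | C/C(=C\COc1cc(O)c2ccc(=O)oc2c1)CC/C=C(\C)C[C@@H](O)[C@H](O)C(C)(C)O | target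

Total step count: 12. Longest linear sequence: 9 steps (steps 1–7, 11 and 12); steps 8–10 form the coumarin branch.

Steps most likely to fail

Step 11. The alkenyl transfer may lose out to methyl transfer from residual Al–CH3 groups, to Lewis-acid-induced self-condensation of the chloromethyl ether on ring A, or to addition of the organoaluminium to the lactone. The fallback uses known chemistry and sets out from 13. The same methylalumination is followed by conversion into the lithium alanate with n-BuLi and capture by paraformaldehyde, which should give (2E,6E)-8-{(4R,5S)-2,2-dimethyl-5-[2-(triethylsilyloxy)propan-2-yl]-1,3-dioxolan-4-yl}-3,7-dimethylocta-2,6-dien-1-ol F1. CBr4 and PPh3 would convert it into the allylic bromide F2, and O7-alkylation of 14 by F2 (K2CO3, acetone) would come back to the route at 21, which the aqueous acid of step 12 turns into 23.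

Step 8. Site selection between O7 and O5 may be poor and double alkylation may compete. The fallback sets out from 14 and replaces selective alkylation by selective deprotection. Both phenols are silylated (TBSCl, imidazole) to 5,7-bis[(tert-butyldimethylsilyl)oxy]-2H-chromen-2-one F3. The unhindered 7-silyl ether, which releases the better stabilised oxide, is then cleaved (Cs2CO3, DMF/H2O, 0 °C) to 5-[(tert-butyldimethylsilyl)oxy]-7-hydroxy-2H-chromen-2-one F4. Etherification of F4 (NaH, ClCH2SMe) comes back at 16.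

Step 5. The alkenylnickel intermediate may isomerise and erode the E geometry, or the Grignard reagent may open the acetonide at the temperature needed. The fallback sets out from 7 and builds the C6'=C7' alkene by carbometalation and cross-coupling instead.
- Displacement of the triflate by LiC≡CSiMe3 (THF/DMPU, −78 °C) gives the silylalkyne F5.
- K2CO3 in MeOH frees the terminal alkyne F6.
- Cp2ZrCl2-catalysed methylalumination and then I2 give the (E)-alkenyl iodide F7.
- Pd(PPh3)4-catalysed Negishi coupling with the homopropargylzinc reagent F8 (from (4-iodobut-1-yn-1-yl)trimethylsilane and zinc dust) gives the silylated enyne F9.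
- K2CO3 in MeOH comes back at 13.

Further compounds
F1 | step 11 | (2E,6E)-8-{(4R,5S)-2,2-dimethyl-5-[2-(triethylsilyloxy)propan-2-yl]-1,3-dioxolan-4-yl}-3,7-dimethylocta-2,6-dien-1-ol | OC/C=C(\C)CC/C=C(\C)C[C@H]1OC(C)(C)O[C@@H]1C(C)(C)O[Si](CC)(CC)CC
F2 | step 11 | (4R,5S)-4-[(2E,6E)-8-bromo-2,6-dimethylocta-2,6-dien-1-yl]-2,2-dimethyl-5-[2-(triethylsilyloxy)propan-2-yl]-1,3-dioxolane | BrC/C=C(\C)CC/C=C(\C)C[C@H]1OC(C)(C)O[C@@H]1C(C)(C)O[Si](CC)(CC)CC
F3 | step 8 | 5,7-bis[(tert-butyldimethylsilyl)oxy]-2H-chromen-2-one | O=c1ccc2c(O[Si](C)(C)C(C)(C)C)cc(O[Si](C)(C)C(C)(C)C)cc2o1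
F4 | step 8 | 5-[(tert-butyldimethylsilyl)oxy]-7-hydroxy-2H-chromen-2-one | O=c1ccc2c(O[Si](C)(C)C(C)(C)C)cc(O)cc2o1
F5 | step 5 | (3-{(4R,5S)-2,2-dimethyl-5-[2-(triethylsilyloxy)propan-2-yl]-1,3-dioxolan-4-yl}prop-1-yn-1-yl)trimethylsilane | C[Si](C)(C)C#CC[C@H]1OC(C)(C)O[C@@H]1C(C)(C)O[Si](CC)(CC)CC
F6 | step 5 | (4R,5S)-2,2-dimethyl-4-(prop-2-yn-1-yl)-5-[2-(triethylsilyloxy)propan-2-yl]-1,3-dioxolane | C#CC[C@H]1OC(C)(C)O[C@@H]1C(C)(C)O[Si](CC)(CC)CC
F7 | step 5 | (4R,5S)-4-[(2E)-3-iodo-2-methylprop-2-en-1-yl]-2,2-dimethyl-5-[2-(triethylsilyloxy)propan-2-yl]-1,3-dioxolane | I/C=C(\C)C[C@H]1OC(C)(C)O[C@@H]1C(C)(C)O[Si](CC)(CC)CC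
F8 | step 5 | [4-(trimethylsilyl)but-3-yn-1-yl]zinc iodide | C[Si](C)(C)C#CCC[Zn]I
F9 | step 5 | [(5E)-7-{(4R,5S)-2,2-dimethyl-5-[2-(triethylsilyloxy)propan-2-yl]-1,3-dioxolan-4-yl}-6-methylhept-5-en-1-yn-1-yl]trimethylsilane | C[Si](C)(C)C#CCC/C=C(\C)C[C@H]1OC(C)(C)O[C@@H]1C(C)(C)O[Si](CC)(CC)CC
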